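I start at the flat end of the run.

in all of them: Z 0.097 M; L 7.4 mM (held); temperature −20 °C

| run | J | remark | time |
|---|---|---|---|
| autumn | 4.8 mM | the very flask that is asked about, followed so far |  |
| dusk | 9.6 mM | run made earlier |  |
| flask | 4.8 mM |  | 3.0 h |

- autumn (time / min: E / %, Z / %): 15.0: 34.4, 43.5; 30.0: 45.4, 15.7; 80.0: 54.5, 0; 180: 55.9, 0
- dusk (time / min: E / %, Z / %): 2.50: 19.2, 77.1; 5.00: 29.7, 57.6; 8.00: 38.8, 39.9; 10.0: 43.5, 30.8

(readings scatter by 1 percentage point)

- Friday's: at 3.0 h add J, 100% of the amount charged, then wait 1.5 h
- Saturday's: at 3.0 h raise the temperature by 10 K, then wait 1.5 h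
- Thursday's: at 3.0 h take out 90% of the E then present, then wait 1.5 h
- Tuesday's: change nothing and wait 1.5 h more

- E, in percent of the Z first charged, at 3.0 h
- what to do for the largest gain in E; "none" if nothing gains more than 2 percentage points (Friday's / Saturday's / Thursday's / Tuesday's / none)
- E present, with what was taken out counted in, in percent of the Z first charged, after Friday's
- E present, with what was taken out counted in, in percent of the Z first charged, after Saturday's

- E taken out counts as made
- at the start none of L is in solution
- additions bring no volume worth counting
- the earlier runs do not show what temperature does; that part of a forecast is a guess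

1. In the autumn flask Z reads 0% at 80.0 min, and E reads 54.5% there and 55.9% at 180 min. Their mean, 55.2%, is what I carry: the E share, the fraction of the Z charged that stands as E once the flask has stopped changing.

2. In the dusk flask E is 83.8% of the Z used at 2.50 min but 62.9% at 10.0 min. So E comes first and part of it then passes into something unseen. In the autumn flask that loss stops with E still there, so I read an equilibrium, thermodynamic control of E against its partner.

3. Waiting: the late autumn readings agree within their scatter, so Tuesday's gains nothing by my reckoning, and E at 3.0 h is the share.

4. More J: the logarithm of the fraction of Z left falls twice as fast in the dusk flask, with twice the J. But in the autumn flask Z already reads 0%, and a catalyst leaves an equilibrium where it stands. I expect no gain from Friday's.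

5. Heat: these runs show no temperature, so for Saturday's I keep the share and call that a guess.

6. Taking out: I reckon with what is left. After Thursday's, 50.3% remains in the flask. In the autumn flask E already reads 53.9% of the Z used at 30.0 min, close to the share, and that time is shorter than the wait. So the remainder returns to the share, and E counted with what was taken out comes to 77.5%.

The forecast gives 55.4% now, 55.5% after Friday's, 55.5% after Saturday's, and chooses Thursday's: “Removing 90% of E leaves about 50% total”.

The flask gives 54.6%, 54.6% after Friday's and 58.6% after Saturday's, and the best choice is Thursday's, which gains 22 percentage points.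

    G + J ⇌ D (K = 170 M⁻¹, k = 13.0 M⁻¹ s⁻¹, Ea = 47.0 kJ mol⁻¹, ΔH = −78.0 kJ mol⁻¹)
    Z + D ⇌ Q (K = 200 M⁻¹, k = 0.500 M⁻¹ s⁻¹, Ea = 41.0 kJ mol⁻¹, ΔH = −63.0 kJ mol⁻¹)
    Q → J + E (k = 0.100 s⁻¹, Ea = 68.0 kJ mol⁻¹)
    E ⇌ X (K = 0.830, k = 0.00430 s⁻¹, Ea = 64.0 kJ mol⁻¹, ΔH = −9.00 kJ mol⁻¹)
    L ⇌ G, rate k5*(csat - [G]) (kL = 1.30 s⁻¹)
    (constants at −20 °C)

By 18.0 min the flask has Z at 35.0%, with J, D and Q turning it into E while E passes on into X. From 90.0 min, with Z at 0.152%, E and X stand at 54.6% and 45.4%, and the relaxation half-life of that pair, both ways together, is 1.22 min, short against 3.0 h. For this flask, then, the X is a store within reach, and taking out E draws on it.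

At 5 °C, the neighbour flask, the share read at −20 °C gives 55.0% of E. The computed flask stands at 63.7%, which is 8.7 points above that reckoning.

The runs were generated by integration with constants of no real substance, and the scatter is random.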